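**Plan**
- Retrosynthesis: the two isobutyrate C–O bonds are cut first, then C11=C12 (cross-metathesis with a C12–C15 vinyl diol), then C8–C10 (alkenyl triflate/allyl coupling), then the C5 oxygen is traced back to a C8(=O)–O–C5 lactone, and last the ring bonds C2–C3 and C1–C6 (Diels–Alder).
- Enabling feature: the cyclohexene C1–C6 carries its two carbon substituents para (C8 on C1, C7H2O on C4), the footprint of a 2-substituted butadiene plus an acrylate. The C5 oxygen is 1,3-cis to C8, so C8 as a carboxylate can deliver it through a bridging five-membered lactone.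
- Forward: diene (2 steps), catalytic asymmetric Diels–Alder closing the only ring, iodolactone, allylic lactone, N-methoxy-N-methylamide, methyl ketone, enol triflate, allyl coupling, cross-metathesis with the C12–C15 diol, then desilylation, double isobutyrylation and final desilylation.
- Stereochemistry: C1 from the chiral oxazaborolidinium catalyst; C5 from C1 through the lactone tether; C13 from a Pd-catalysed dynamic kinetic asymmetric opening of racemic isoprene monoxide; C11=C12 (E) from the metathesis.

Key step: step 3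

Numbering used throughout: ring C1 (CH bearing the side chain), C2, C3, C4 (bears C7H2O), C5 (carbinol), C6; chain C8 (=C9H2), C10, C11=C12, C13 (C14H3, OH), C15H2O. TBS = tert-butyl(dimethyl)silyl; TIPS = tri(propan-2-yl)silyl.

Assumption 1: the (R)-configured oxazaborolidinium catalyst is taken to expose the acrylate face that leads to (S)-5, by analogy with its behaviour toward unsubstituted butadiene; if the sense were opposite, the (S)-catalyst would be used with nothing else changed.

Assumption 2: the (S,S)-configured bis(phosphinobenzamide) ligand is taken to give (R)-15, by analogy with the sense reported for vinyl oxiranes; otherwise its mirror image would be used.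

**Step 1**
Reactants: 1 2-methyl-2-vinyloxirane (isoprene monoxide, racemic)
Product: 2 2-methylidenebut-3-en-1-ol
Conditions: LiN(iPr)2, Et2O, 0 °C → rt; aq. NH4Cl
Reagents that add atoms: none
Why: Lithium amide-induced epoxide-to-allylic-alcohol isomerisation (β-elimination), in which removal of a methyl proton opens the oxirane at the quaternary carbon and should give the cross-conjugated dienol without any stereochemical issue.

**Step 2**
Reactants: 2 2-methylidenebut-3-en-1-ol
Product: 3 tert-butyl(dimethyl)[(2-methylidenebut-3-en-1-yl)oxy]silane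
Conditions: TBSCl, imidazole, CH2Cl2, 0 °C → rt
Reagents that add atoms: tert-butyl(chloro)dimethylsilane, CC(C)(C)[Si](C)(C)Cl
Why: Standard imidazole-promoted silylation of a primary alcohol, which masks C7–OH as an ether that should survive the Lewis acid, the bases and the organometallic reagents used later.

**Step 3**
Reactants: 3 tert-butyl(dimethyl)[(2-methylidenebut-3-en-1-yl)oxy]silane (1.5 equiv); 4 2,2,2-trifluoroethyl acrylate
Product: 5 2,2,2-trifluoroethyl (S)-4-(TBS-oxymethyl)cyclohex-3-ene-1-carboxylate
Conditions: (R)-1-(2-methylphenyl)-3,3-diphenyltetrahydro-1H,3H-pyrrolo[1,2-c][1,3,2]oxazaborole (20 mol %), HN(SO2CF3)2 (17 mol %), CH2Cl2, −78 → 0 °C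
Reagents that add atoms: none
Why: The acrylate carbonyl binds to the cationic boron of the N-protonated oxazaborolidine, which lowers its LUMO and blocks one face of the s-trans dienophile, and the s-cis diene then adds in a concerted, asynchronous, suprafacial [4+2] cycloaddition that forms C2–C3 and C1–C6 together. The closest known reaction type is the oxazaborolidinium triflimide-catalysed Diels–Alder reaction of butadiene and 2-substituted butadienes with 2,2,2-trifluoroethyl acrylate. The cyclohexene ring closes in the intermolecular [4+2] mode, both σ-bonds arising in one step and the new alkene appearing at C4=C5. C1, the only new stereocentre, is controlled by the catalyst, which leaves a single enantioface of the acrylate α-carbon open (Assumption 1). The step needs para regioselectivity and high enantioselectivity; the first should follow from the larger HOMO coefficient at the diene terminus next to the C7-bearing carbon (future C3) pairing with the acrylate β-carbon (C2), the second from the tight binding of the electron-poor trifluoroethyl ester. Keeping the oxazaborolidine in slight excess over the acid should leave no free HN(SO2CF3)2 to attack the silyl ether or the diene.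

**Step 4**
Reactants: 5 trifluoroethyl ester
Product: 6 (S)-4-(TBS-oxymethyl)cyclohex-3-ene-1-carboxylic acid
Conditions: LiOH, THF/H2O, 0 °C; then 1 M HCl to pH 4, 0 °C
Reagents that add atoms: lithium hydroxide, [Li+].[OH-]
Why: Saponification of the activated trifluoroethyl ester should be fast at 0 °C, well ahead of enolisation at C1, and the primary silyl ether tolerates the brief cold acidification.

**Step 5**
Reactants: 6 carboxylic acid
Product: 7 (1S,4R,5S)-4-iodo-4-(TBS-oxymethyl)-6-oxabicyclo[3.2.1]octan-7-one (lactone oxygen on C5 cis to C1–C8, iodine on C4 trans to that oxygen)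
Conditions: I2, KI, NaHCO3, THF/H2O, 0 °C → rt, dark; aq. Na2S2O3
Reagents that add atoms: iodine, II
Why: Kinetic iodolactonisation, in which the iodonium ion on the C4=C5 face opposite to the carboxylate is opened anti by the axial carboxylate at C5 in the five-membered-lactone (6-oxabicyclo[3.2.1]) mode, so the C5–O bond must form cis to C1–C8 and C5 is set (S) by the tether, while the inductively withdrawing C7 oxygen disfavours charge build-up and attack at C4.

**Step 6**
Reactants: 7 iodolactone
Product: 8 (1S,5S)-4-(TBS-oxymethyl)-6-oxabicyclo[3.2.1]oct-3-en-7-one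
Conditions: DBU, toluene, 80 °C
Reagents that add atoms: none
Why: E2 dehydroiodination, in which the axial tertiary iodide on C4 has an antiperiplanar ring hydrogen only on C3 (H5 is syn and loss of a C7 hydrogen would give a less stable exocyclic enol ether), so the alkene should be placed at C3=C4 and the allylic lactone results.

**Step 7**
Reactants: 8 allylic bicyclic lactone
Product: 9 (1S,5S)-5-hydroxy-N-methoxy-N-methyl-4-(TBS-oxymethyl)cyclohex-3-ene-1-carboxamide
Conditions: MeNH(OMe)·HCl, iPrMgCl, THF, −20 → 0 °C; aq. NH4Cl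
Reagents that add atoms: N,O-dimethylhydroxylamine hydrochloride, CNOC.Cl
Why: Aminolysis of a lactone by a magnesium amide (Weinreb amide formation) proceeds by acyl–oxygen cleavage with release of the bicyclic strain, so the C5–O bond is never broken and C5–OH is freed with its configuration intact.

**Step 8**
Reactants: 9 hydroxy amide
Product: 10 (1S,5S)-N-methoxy-N-methyl-4-(TBS-oxymethyl)-5-(TIPS-oxy)cyclohex-3-ene-1-carboxamide
Conditions: TIPSOTf, 2,6-lutidine, CH2Cl2, −78 → 0 °C
Reagents that add atoms: tri(propan-2-yl)silyl trifluoromethanesulfonate, CC(C)[Si](C(C)C)(C(C)C)OS(=O)(=O)C(F)(F)F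
Why: Silyl triflate silylation should cap the hindered secondary allylic alcohol quickly, before it can relactonise, and gives an ether that will outlast the later selective removal of the primary TBS group.

**Step 9**
Reactants: 10 N-methoxy-N-methylamide
Product: 11 1-[(1S,5S)-4-(TBS-oxymethyl)-5-(TIPS-oxy)cyclohex-3-en-1-yl]ethan-1-one
Conditions: MeMgBr, THF, 0 °C; aq. NH4Cl
Reagents that add atoms: methylmagnesium bromide, C[Mg]Br
Why: Weinreb ketone synthesis, in which chelation stops the Grignard addition after one methyl group so that the C8 methyl ketone should be obtained without a tertiary alcohol and without epimerising C1.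

**Step 10**
Reactants: 11 methyl ketone
Product: 13 1-[(1S,5S)-4-(TBS-oxymethyl)-5-(TIPS-oxy)cyclohex-3-en-1-yl]ethenyl trifluoromethanesulfonate, via potassium enolate 12 (not isolated)
Conditions: KN(SiMe3)2, THF, −78 °C; then PhN(SO2CF3)2, −78 → 0 °C; aq. NH4Cl
Reagents that add atoms: N-phenylbis(trifluoromethanesulfonimide), O=S(=O)(N(c1ccccc1)S(=O)(=O)C(F)(F)F)C(F)(F)F
Why: Kinetic deprotonation by the hindered amide base at −78 °C should remove a methyl proton and not the tertiary C1–H, so C1 is not epimerised, and O-sulfonylation of the enolate gives the 1,1-disubstituted enol triflate with C9 as the methylidene carbon.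

**Step 11**
Reactants: 13 enol triflate
Product: 14 2-[(1S,5S)-4-(TBS-oxymethyl)-5-(TIPS-oxy)cyclohex-3-en-1-yl]penta-1,4-diene
Conditions: allylSnBu3, Pd(PPh3)4 (5 mol %), LiCl, THF, 65 °C
Reagents that add atoms: allyltributylstannane, C=CC[Sn](CCCC)(CCCC)CCCC
Why: Stille coupling of an alkenyl triflate with an allylstannane (oxidative addition to zerovalent palladium, chloride-assisted transmetallation, reductive elimination) should form C8–C10 and deliver the skipped diene with the silyl ethers untouched.

**Step 12**
Reactants: 1 2-methyl-2-vinyloxirane (racemic)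
Product: 15 (R)-2-methylbut-3-ene-1,2-diol
Conditions: Pd2(dba)3·CHCl3 (1 mol %), (1S,2S)-N,N'-(cyclohexane-1,2-diyl)bis[2-(diphenylphosphanyl)benzamide] (3 mol %), BEt3 (1 mol %), NaHCO3, CH2Cl2/H2O, rt
Reagents that add atoms: water, O (its oxygen is relayed through hydrogencarbonate, [Na+].OC([O-])=O, which is regenerated)
Why: Pd-catalysed dynamic kinetic asymmetric allylic substitution (Tsuji–Trost type) of the vinyl oxirane, in which the π-allyl complexes from both enantiomers interconvert faster than they are captured and the chiral ligand pocket, with boron-assisted delivery of the oxygen nucleophile to the substituted allyl terminus, should set C13 as (R) (Assumption 2).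

**Step 13**
Reactants: 14 skipped diene; 15 (R)-2-methylbut-3-ene-1,2-diol (3 equiv)
Product: 16 (2R,3E)-6-[(1S,5S)-4-(TBS-oxymethyl)-5-(TIPS-oxy)cyclohex-3-en-1-yl]-2-methylhepta-3,6-diene-1,2-diol
Conditions: second-generation Hoveyda–Grubbs catalyst (H2IMes)Cl2Ru=CH(C6H4-2-OiPr) (5 mol %; H2IMes = 1,3-dimesitylimidazolidin-2-ylidene), 1,4-benzoquinone (10 mol %), CH2Cl2, 40 °C
Reagents that add atoms: none
Why: Olefin cross-metathesis between the monosubstituted alkene of 14 and the vinyl group of 15, a hindered allylic-carbinol olefin that homodimerises slowly, should be selective because the 1,1-disubstituted and trisubstituted alkenes do not engage, and the quaternary C13 enforces the E geometry at C11=C12.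

**Step 14**
Reactants: 16 bis-silyl ether diol
Product: 17 (2R,3E)-6-[(1S,5S)-4-(hydroxymethyl)-5-(TIPS-oxy)cyclohex-3-en-1-yl]-2-methylhepta-3,6-diene-1,2-diol
Conditions: HF·pyridine, pyridine, THF, 0 °C
Reagents that add atoms: none
Why: Buffered HF·pyridine desilylation should discriminate on steric grounds, cleaving the unhindered primary TBS ether while the hindered secondary TIPS ether and the acid-sensitive tertiary allylic alcohol are left alone.

**Step 15**
Reactants: 17 triol
Product: 18 (2R,3E)-2-hydroxy-2-methyl-6-[(1S,5S)-4-{[(2-methylpropanoyl)oxy]methyl}-5-(TIPS-oxy)cyclohex-3-en-1-yl]hepta-3,6-dien-1-yl 2-methylpropanoate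
Conditions: iPrCOCl (2.3 equiv), pyridine, 4-(dimethylamino)pyridine (cat.), CH2Cl2, 0 °C
Reagents that add atoms: isobutyryl chloride, CC(C)C(=O)Cl
Why: Acylation with an acid chloride and pyridine should esterify both primary hydroxyls (O7 and O15) in one operation, while the tertiary C13 alcohol is too hindered to react at 0 °C and O5 is still silylated.

**Step 16**
Reactants: 18 silylated diester
Product: 19 (2R,3E)-2-hydroxy-6-[(1S,5S)-5-hydroxy-4-{[(2-methylpropanoyl)oxy]methyl}cyclohex-3-en-1-yl]-2-methylhepta-3,6-dien-1-yl 2-methylpropanoate (the target)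
Conditions: Bu4NF, AcOH (1:1), THF, rt
Reagents that add atoms: none
Why: Fluoride-driven cleavage of the secondary silyl ether under acetic acid buffering should keep the medium non-basic, so that the isobutyrates neither hydrolyse nor migrate from O7 to O5 and no stereocentre is touched.

**Compound list**
1 | 2-methyl-2-vinyloxirane (isoprene monoxide, racemic) | CC1(C=C)CO1 | starting material
2 | 2-methylidenebut-3-en-1-ol | C=CC(=C)CO | intermediate
3 | tert-butyl(dimethyl)[(2-methylidenebut-3-en-1-yl)oxy]silane | C=CC(=C)CO[Si](C)(C)C(C)(C)C | intermediate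
4 | 2,2,2-trifluoroethyl acrylate | C=CC(=O)OCC(F)(F)F | starting material
5 | 2,2,2-trifluoroethyl (S)-4-{[tert-butyl(dimethyl)silyl]oxymethyl}cyclohex-3-ene-1-carboxylate | O=C(OCC(F)(F)F)[C@H]1CCC(CO[Si](C)(C)C(C)(C)C)=CC1 | intermediate
6 | (S)-4-{[tert-butyl(dimethyl)silyl]oxymethyl}cyclohex-3-ene-1-carboxylic acid | OC(=O)[C@H]1CCC(CO[Si](C)(C)C(C)(C)C)=CC1 | intermediate
7 | (1S,4R,5S)-4-{[tert-butyl(dimethyl)silyl]oxymethyl}-4-iodo-6-oxabicyclo[3.2.1]octan-7-one | O=C1O[C@H]2C[C@@H]1CC[C@@]2(I)CO[Si](C)(C)C(C)(C)C | intermediate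
8 | (1S,5S)-4-{[tert-butyl(dimethyl)silyl]oxymethyl}-6-oxabicyclo[3.2.1]oct-3-en-7-one | O=C1O[C@H]2C[C@@H]1CC=C2CO[Si](C)(C)C(C)(C)C | intermediate
9 | (1S,5S)-4-{[tert-butyl(dimethyl)silyl]oxymethyl}-5-hydroxy-N-methoxy-N-methylcyclohex-3-ene-1-carboxamide | CON(C)C(=O)[C@H]1CC=C(CO[Si](C)(C)C(C)(C)C)[C@@H](O)C1 | intermediate
10 | (1S,5S)-4-{[tert-butyl(dimethyl)silyl]oxymethyl}-N-methoxy-N-methyl-5-{[tri(propan-2-yl)silyl]oxy}cyclohex-3-ene-1-carboxamide | CON(C)C(=O)[C@H]1CC=C(CO[Si](C)(C)C(C)(C)C)[C@@H](O[Si](C(C)C)(C(C)C)C(C)C)C1 | intermediate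
11 | 1-[(1S,5S)-4-{[tert-butyl(dimethyl)silyl]oxymethyl}-5-{[tri(propan-2-yl)silyl]oxy}cyclohex-3-en-1-yl]ethan-1-one | CC(=O)[C@H]1CC=C(CO[Si](C)(C)C(C)(C)C)[C@@H](O[Si](C(C)C)(C(C)C)C(C)C)C1 | intermediate
12 | potassium 1-[(1S,5S)-4-{[tert-butyl(dimethyl)silyl]oxymethyl}-5-{[tri(propan-2-yl)silyl]oxy}cyclohex-3-en-1-yl]ethen-1-olate | [K+].[O-]C(=C)[C@H]1CC=C(CO[Si](C)(C)C(C)(C)C)[C@@H](O[Si](C(C)C)(C(C)C)C(C)C)C1 | intermediate (not isolated)
13 | 1-[(1S,5S)-4-{[tert-butyl(dimethyl)silyl]oxymethyl}-5-{[tri(propan-2-yl)silyl]oxy}cyclohex-3-en-1-yl]ethenyl trifluoromethanesulfonate | C=C(OS(=O)(=O)C(F)(F)F)[C@H]1CC=C(CO[Si](C)(C)C(C)(C)C)[C@@H](O[Si](C(C)C)(C(C)C)C(C)C)C1 | intermediate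
14 | 2-[(1S,5S)-4-{[tert-butyl(dimethyl)silyl]oxymethyl}-5-{[tri(propan-2-yl)silyl]oxy}cyclohex-3-en-1-yl]penta-1,4-diene | C=CCC(=C)[C@H]1CC=C(CO[Si](C)(C)C(C)(C)C)[C@@H](O[Si](C(C)C)(C(C)C)C(C)C)C1 | intermediate
15 | (R)-2-methylbut-3-ene-1,2-diol | C=C[C@@](C)(O)CO | intermediate
16 | (2R,3E)-6-[(1S,5S)-4-{[tert-butyl(dimethyl)silyl]oxymethyl}-5-{[tri(propan-2-yl)silyl]oxy}cyclohex-3-en-1-yl]-2-methylhepta-3,6-diene-1,2-diol | C=C(C/C=C/[C@@](C)(O)CO)[C@H]1CC=C(CO[Si](C)(C)C(C)(C)C)[C@@H](O[Si](C(C)C)(C(C)C)C(C)C)C1 | intermediate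
17 | (2R,3E)-6-[(1S,5S)-4-(hydroxymethyl)-5-{[tri(propan-2-yl)silyl]oxy}cyclohex-3-en-1-yl]-2-methylhepta-3,6-diene-1,2-diol | C=C(C/C=C/[C@@](C)(O)CO)[C@H]1CC=C(CO)[C@@H](O[Si](C(C)C)(C(C)C)C(C)C)C1 | intermediate
18 | (2R,3E)-2-hydroxy-2-methyl-6-[(1S,5S)-4-{[(2-methylpropanoyl)oxy]methyl}-5-{[tri(propan-2-yl)silyl]oxy}cyclohex-3-en-1-yl]hepta-3,6-dien-1-yl 2-methylpropanoate | C=C(C/C=C/[C@@](C)(O)COC(=O)C(C)C)[C@H]1CC=C(COC(=O)C(C)C)[C@@H](O[Si](C(C)C)(C(C)C)C(C)C)C1 | intermediate
19 | (2R,3E)-2-hydroxy-6-[(1S,5S)-5-hydroxy-4-{[(2-methylpropanoyl)oxy]methyl}cyclohex-3-en-1-yl]-2-methylhepta-3,6-dien-1-yl 2-methylpropanoate | C=C(C/C=C/[C@@](C)(O)COC(=O)C(C)C)[C@H]1CC=C(COC(=O)C(C)C)[C@@H](O)C1 | target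

**Step count**
Total: 16 steps. Longest linear sequence: 15 steps (steps 1–11 and 13–16); step 12 prepares the C12–C15 fragment.

**Steps most likely to fail**

Step 3 (Diels–Alder). Facial control could erode through an uncatalysed or weakly bound pathway, or the cationic catalyst could strip the silyl ether or oligomerise the diene. The fallback moves stereocontrol from the catalyst to a covalently bound auxiliary while keeping the same two bonds and the same ring closure. It sets out from diene 3, which would be combined with (R)-3-acryloyl-4-benzyl-1,3-oxazolidin-2-one F1 (from the commercial oxazolidinone and acryloyl chloride) under Et2AlCl in CH2Cl2 at −78 °C. The chelated s-cis acrylimide is attacked on the face away from the benzyl group, which should give (R)-4-benzyl-3-[(S)-4-{[tert-butyl(dimethyl)silyl]oxymethyl}cyclohex-3-ene-1-carbonyl]-1,3-oxazolidin-2-one F2. Cleavage with LiOH/H2O2 in THF/H2O would release the auxiliary and return to the route at acid 6.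

Step 5 (iodolactonisation). The iodonium ion could be captured at the more substituted C4, giving the six-membered bridged lactone, or the silyl ether oxygen could take part. The fallback installs the C5 oxygen through an oxirane that is opened in SN2 fashion at its less substituted carbon. It sets out from ester 5, which would be desilylated with HF·pyridine to 2,2,2-trifluoroethyl (S)-4-(hydroxymethyl)cyclohex-3-ene-1-carboxylate F3. Sharpless asymmetric epoxidation (Ti(OiPr)4, D-(−)-diethyl tartrate, t-BuOOH, 4 Å molecular sieves, CH2Cl2, −20 °C) should place the oxirane on the ring face opposite to the ester by reagent control, giving 2,2,2-trifluoroethyl (1S,4R,5R)-4,5-epoxy-4-(hydroxymethyl)cyclohexane-1-carboxylate F4. Saponification with LiOH would let the carboxylate (assisted by Ti(OiPr)4 on the free acid if needed) open the oxirane at C5 with inversion to (1S,4R,5S)-4-hydroxy-4-(hydroxymethyl)-6-oxabicyclo[3.2.1]octan-7-one F5. Silylation of the primary hydroxyl (TBSCl, imidazole) would give (1S,4R,5S)-4-{[tert-butyl(dimethyl)silyl]oxymethyl}-4-hydroxy-6-oxabicyclo[3.2.1]octan-7-one F6, and anti-dehydration of the tertiary C4 alcohol (SOCl2, pyridine, 0 °C) would return to the route at lactone 8.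

Step 13 (cross-metathesis). On the advanced skipped diene 14, ruthenium hydride species could move the C8=C9 or C11 alkene into conjugation, the allyl terminus could homodimerise, or turnover could stall with the hindered carbinol olefin. The fallback joins the fragments at C10–C11 by a π-allylpalladium coupling instead. It sets out from triflate 13 and diol 15. Triflate 13 would be converted with Me3SnSnMe3, Pd(PPh3)4 and LiCl in THF at 60 °C into trimethyl{1-[(1S,5S)-4-{[tert-butyl(dimethyl)silyl]oxymethyl}-5-{[tri(propan-2-yl)silyl]oxy}cyclohex-3-en-1-yl]ethenyl}stannane F7. Diol 15 would undergo cross-metathesis with an excess of inexpensive (Z)-but-2-ene-1,4-diyl diacetate (same ruthenium catalyst) to give (2E,4R)-4,5-dihydroxy-4-methylpent-2-en-1-yl acetate F8. Stille coupling of F7 with F8 (Pd2(dba)3, LiCl, DMF, rt → 50 °C) should take place at the unhindered allyl terminus with retention of the E geometry and return to the route at 16.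

**Further compounds**
F1 | step 3 | (R)-3-acryloyl-4-benzyl-1,3-oxazolidin-2-one | C=CC(=O)N1[C@H](Cc2ccccc2)COC1=O
F2 | step 3 | (R)-4-benzyl-3-[(S)-4-{[tert-butyl(dimethyl)silyl]oxymethyl}cyclohex-3-ene-1-carbonyl]-1,3-oxazolidin-2-one | O=C([C@H]1CCC(CO[Si](C)(C)C(C)(C)C)=CC1)N1[C@H](Cc2ccccc2)COC1=O
F3 | step 5 | 2,2,2-trifluoroethyl (S)-4-(hydroxymethyl)cyclohex-3-ene-1-carboxylate | O=C(OCC(F)(F)F)[C@H]1CCC(CO)=CC1
F4 | step 5 | 2,2,2-trifluoroethyl (1S,4R,5R)-4,5-epoxy-4-(hydroxymethyl)cyclohexane-1-carboxylate | O=C(OCC(F)(F)F)[C@H]1CC[C@]2(CO)O[C@@H]2C1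
F5 | step 5 | (1S,4R,5S)-4-hydroxy-4-(hydroxymethyl)-6-oxabicyclo[3.2.1]octan-7-one | O=C1O[C@H]2C[C@@H]1CC[C@@]2(O)CO
F6 | step 5 | (1S,4R,5S)-4-{[tert-butyl(dimethyl)silyl]oxymethyl}-4-hydroxy-6-oxabicyclo[3.2.1]octan-7-one | O=C1O[C@H]2C[C@@H]1CC[C@@]2(O)CO[Si](C)(C)C(C)(C)C
F7 | step 13 | trimethyl{1-[(1S,5S)-4-{[tert-butyl(dimethyl)silyl]oxymethyl}-5-{[tri(propan-2-yl)silyl]oxy}cyclohex-3-en-1-yl]ethenyl}stannane | C=C([Sn](C)(C)C)[C@H]1CC=C(CO[Si](C)(C)C(C)(C)C)[C@@H](O[Si](C(C)C)(C(C)C)C(C)C)C1
F8 | step 13 | (2E,4R)-4,5-dihydroxy-4-methylpent-2-en-1-yl acetate | CC(=O)OC/C=C/[C@@](C)(O)CO
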